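## Retrosynthetic overview

1. The ten-membered ring is closed last at C9–C10 by an electrochemical, Ni-catalysed coupling of a primary alkyl bromide with an (E)-alkenyl iodide; the acyclic precursor already carries all five stereocentres and both esters.
2. The alkenyl iodide comes from cross-metathesis of a terminal alkene with an isopropenylboronate, then iododeboronation; the angelate comes from Mitsunobu inversion of a (3R)-homoallylic alcohol made by allylboration of an α,β-epoxy aldehyde.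
3. The epoxy aldehyde comes from hydroxyl-directed epoxidation of an (E)-allylic 1,4-diol, itself made by Wittig olefination of an α-hydroxy aldehyde.
4. The α-hydroxy aldehyde with its C9 bromide comes from ozonolytic radical fragmentation of cis-piperitol, made from (R)-piperitone (C7 bought, C6 set by substrate-controlled reduction).
5. Ring order: oxirane first (step 4), ten-membered carbocycle last (step 10).

Atom labels C1–C15 follow germacrane numbering of the target: C3 (angelate), C4–C5 (epoxide; C15 = methyl on C4), C6 (acetate), C7 (isopropyl), C1=C10 (C14 = methyl on C10).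

Assumption: natural (R)-(−)-piperitone (Eucalyptus dives oil) is available cheaply in enantiopure form; it is the only source of chirality.

## Route

Step 1
Reactants: 1 (6R)-3-methyl-6-(propan-2-yl)cyclohex-2-en-1-one
Product: 2 (1S,6R)-3-methyl-6-(propan-2-yl)cyclohex-2-en-1-ol
Conditions: LiBH(s-Bu)3, THF, −78 °C; then H2O
Reagents that add atoms: none
Why: Bulky-hydride 1,2-reduction of the β-substituted enone; equatorial attack, as with 2-alkylcyclohexanones, gives the cis alcohol, so the bought C7 centre sets C6 as (S).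

Step 2
Reactants: 2 (1S,6R)-3-methyl-6-(propan-2-yl)cyclohex-2-en-1-ol
Product: 4 (2S,3R)-5-bromo-2-hydroxy-3-(propan-2-yl)pentanal, via methoxy hydroperoxide 3 (not isolated)
Conditions: O3, CH2Cl2/MeOH, −78 °C; N2 purge; then CuBr2 (3 equiv), FeSO4·7H2O (1.5 equiv), MeOH/H2O, −20 °C to rt; crude 4 used at once
Reagents that add atoms: ozone (O=[O+][O-]); methanol (CO); CuBr2 (Br[Cu]Br)
Why: Ozonolysis in methanol puts the carbonyl oxide on the more substituted alkene carbon, remote from the hydroxyl; one-electron reduction of the α-methoxy hydroperoxide by FeSO4 then triggers alkoxy-radical β-scission (loss of methyl acetate), and the primary C9 radical is brominated by ligand transfer from CuBr2, with both stereocentres untouched.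

Step 3
Reactants: 4 (2S,3R)-5-bromo-2-hydroxy-3-(propan-2-yl)pentanal; 5 2-(triphenylphosphoranylidene)propanal
Product: 7 (2E,4S,5R)-7-bromo-2-methyl-5-(propan-2-yl)hept-2-ene-1,4-diol, via enal 6 (not isolated)
Conditions: 5 (1.2 equiv), toluene, 60 °C; then MeOH, CeCl3·7H2O, NaBH4, 0 °C
Reagents that add atoms: none
Why: Wittig olefination with the formyl-stabilised ylide gives the (E)-trisubstituted enal (C15 methyl cis to C6), and Luche reduction in the same flask reduces only the aldehyde; no stereocentre is formed.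

Step 4
Reactants: 7 (2E,4S,5R)-7-bromo-2-methyl-5-(propan-2-yl)hept-2-ene-1,4-diol
Product: 8 [(2R,3R)-3-[(1S,2R)-4-bromo-1-hydroxy-2-(propan-2-yl)butyl]-2-methyloxiran-2-yl]methanol
Conditions: VO(acac)2 (5 mol%), t-BuOOH, CH2Cl2, 0 °C to rt
Reagents that add atoms: tert-butyl hydroperoxide (CC(C)(C)OO)
Why: Hydroxyl-directed epoxidation; allylic 1,3-strain with the cis C15 methyl holds H-6 in the alkene plane, so vanadium bound to the C6 hydroxyl delivers oxygen to its own face and gives the threo (4R,5R) epoxide.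

Step 5
Reactants: 8 [(2R,3R)-3-[(1S,2R)-4-bromo-1-hydroxy-2-(propan-2-yl)butyl]-2-methyloxiran-2-yl]methanol
Product: 10 (1S,2R)-4-bromo-1-[(2R,3S)-3-formyl-3-methyloxiran-2-yl]-2-(propan-2-yl)butyl acetate, via hydroxy epoxy aldehyde 9 (not isolated)
Conditions: PhI(OAc)2, TEMPO (10 mol%), CH2Cl2, rt; then Ac2O, pyridine, DMAP (cat.), 0 °C
Reagents that add atoms: acetic anhydride (CC(=O)OC(C)=O)
Why: The nitroxyl-catalysed oxidation is selective for the primary alcohol, and acetylation in the same flask installs the C6 acetate; the aldehyde α-carbon is quaternary and cannot epimerise.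

Step 6
Reactants: 10 (1S,2R)-4-bromo-1-[(2R,3S)-3-formyl-3-methyloxiran-2-yl]-2-(propan-2-yl)butyl acetate; 11 4,4,5,5-tetramethyl-2-(prop-2-en-1-yl)-1,3,2-dioxaborolane
Product: 12 (1S,2R)-4-bromo-1-{(2R,3R)-3-[(1R)-1-hydroxybut-3-en-1-yl]-3-methyloxiran-2-yl}-2-(propan-2-yl)butyl acetate
Conditions: 11 (1.5 equiv), toluene, −40 °C to rt; aqueous NaHCO3 work-up
Reagents that add atoms: none
Why: Allylboration through a closed six-membered transition state under non-chelating Cornforth control (C=O anti to the epoxide C–O, allyl group entering between the epoxide oxygen and the methyl) gives mainly the erythro (3R) alcohol; selectivity is expected to be moderate (about 4:1) and the minor epimer is removed by chromatography.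

Step 7
Reactants: 12 (1S,2R)-4-bromo-1-{(2R,3R)-3-[(1R)-1-hydroxybut-3-en-1-yl]-3-methyloxiran-2-yl}-2-(propan-2-yl)butyl acetate; 13 (2Z)-2-methylbut-2-enoic acid
Product: 14 (1S)-1-{(2R,3R)-3-[(1S,2R)-1-(acetyloxy)-4-bromo-2-(propan-2-yl)butyl]-2-methyloxiran-2-yl}but-3-en-1-yl (2Z)-2-methylbut-2-enoate
Conditions: PPh3, DIAD, toluene, 0 °C to rt
Reagents that add atoms: none
Why: Mitsunobu esterification; SN2 displacement of the activated C3 oxygen by the carboxylate inverts C3 to (S) and installs the angelate in one operation under non-basic conditions.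

Step 8
Reactants: 14 (1S)-1-{(2R,3R)-3-[(1S,2R)-1-(acetyloxy)-4-bromo-2-(propan-2-yl)butyl]-2-methyloxiran-2-yl}but-3-en-1-yl (2Z)-2-methylbut-2-enoate; 15 4,4,5,5-tetramethyl-2-(prop-1-en-2-yl)-1,3,2-dioxaborolane
Product: 16 (1S,3Z)-1-{(2R,3R)-3-[(1S,2R)-1-(acetyloxy)-4-bromo-2-(propan-2-yl)butyl]-2-methyloxiran-2-yl}-4-(4,4,5,5-tetramethyl-1,3,2-dioxaborolan-2-yl)pent-3-en-1-yl (2Z)-2-methylbut-2-enoate
Conditions: second-generation Grubbs catalyst (10 mol%), 15 (5 equiv), CH2Cl2, 40 °C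
Reagents that add atoms: none
Why: Olefin cross-metathesis of the terminal alkene with the 1,1-disubstituted boronate; the bulky pinacolboryl group ends trans to the chain (Z by the CIP rules), which fixes the geometry of the future C1=C10 bond, and the trisubstituted angelate alkene is inert.

Step 9
Reactants: 16 (1S,3Z)-1-{(2R,3R)-3-[(1S,2R)-1-(acetyloxy)-4-bromo-2-(propan-2-yl)butyl]-2-methyloxiran-2-yl}-4-(4,4,5,5-tetramethyl-1,3,2-dioxaborolan-2-yl)pent-3-en-1-yl (2Z)-2-methylbut-2-enoate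
Product: 17 (1S,3E)-1-{(2R,3R)-3-[(1S,2R)-1-(acetyloxy)-4-bromo-2-(propan-2-yl)butyl]-2-methyloxiran-2-yl}-4-iodopent-3-en-1-yl (2Z)-2-methylbut-2-enoate
Conditions: N-iodosuccinimide, MeCN, 0 °C to rt, dark
Reagents that add atoms: N-iodosuccinimide (O=C1CCC(=O)N1I)
Why: Ipso-iododeboronation of the alkenylboronate with an N-halosuccinimide proceeds with retention of alkene geometry and gives the (E)-alkenyl iodide (iodine trans to C2) under base-free conditions that spare both esters.

Step 10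
Reactants: 17 (1S,3E)-1-{(2R,3R)-3-[(1S,2R)-1-(acetyloxy)-4-bromo-2-(propan-2-yl)butyl]-2-methyloxiran-2-yl}-4-iodopent-3-en-1-yl (2Z)-2-methylbut-2-enoate
Product: 18 (1R,2S,4E,8R,9S,10R)-9-(acetyloxy)-1,5-dimethyl-8-(propan-2-yl)-11-oxabicyclo[8.1.0]undec-4-en-2-yl (2Z)-2-methylbut-2-enoate
Conditions: NiBr2(dme) (20 mol%), 4,4′-di-tert-butyl-2,2′-bipyridine (24 mol%), n-Bu4NPF6 (0.1 M), DMA, undivided cell, Zn anode, reticulated vitreous carbon cathode, constant current 3 mA, 17 added by syringe pump over 10 h (final 2 mM), 25 °C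
Reagents that add atoms: none
Why: Proposed new method: a ring-closing version of Ni-catalysed electroreductive C(sp3)–C(sp2) cross-electrophile coupling, in which cathodically formed zerovalent nickel adds to the alkenyl C–I bond (much faster than to the alkyl bromide, geometry retained), a monovalent nickel species abstracts bromine from C9, the primary radical is captured by the tethered alkenylnickel and reductive elimination from trivalent nickel forms the C9–C10 bond, with the E-alkene, the trans-epoxide and the vicinal branching limiting the chain to a few turn conformers and slow addition suppressing dimerisation; the closest known reactions are the intermolecular nickel-catalysed electroreductive couplings of alkenyl halides with alkyl halides and the nickel-electrocatalytic decarboxylative alkenylations used for polyene terpenes, and no stereocentre is formed or lies next to a reacting carbon.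

## Compound list

1 | (6R)-3-methyl-6-(propan-2-yl)cyclohex-2-en-1-one, (R)-(−)-piperitone | CC1=CC(=O)[C@@H](C(C)C)CC1 | starting material
2 | (1S,6R)-3-methyl-6-(propan-2-yl)cyclohex-2-en-1-ol, cis-piperitol | CC1=C[C@@H](O)[C@@H](C(C)C)CC1 | intermediate
3 | (2S,3R)-6-hydroperoxy-2-hydroxy-6-methoxy-3-(propan-2-yl)heptanal (both C6 epimers) | O=C[C@@H](O)[C@@H](C(C)C)CCC(C)(OC)OO | intermediate
4 | (2S,3R)-5-bromo-2-hydroxy-3-(propan-2-yl)pentanal | O=C[C@@H](O)[C@@H](C(C)C)CCBr | intermediate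
5 | 2-(triphenylphosphoranylidene)propanal | CC(C=O)=P(c1ccccc1)(c1ccccc1)c1ccccc1 | starting material
6 | (2E,4S,5R)-7-bromo-4-hydroxy-2-methyl-5-(propan-2-yl)hept-2-enal | O=C/C(C)=C/[C@@H](O)[C@@H](C(C)C)CCBr | intermediate
7 | (2E,4S,5R)-7-bromo-2-methyl-5-(propan-2-yl)hept-2-ene-1,4-diol | OC/C(C)=C/[C@@H](O)[C@@H](C(C)C)CCBr | intermediate
8 | [(2R,3R)-3-[(1S,2R)-4-bromo-1-hydroxy-2-(propan-2-yl)butyl]-2-methyloxiran-2-yl]methanol | OC[C@@]1(C)O[C@@H]1[C@@H](O)[C@@H](C(C)C)CCBr | intermediate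
9 | (2S,3R)-3-[(1S,2R)-4-bromo-1-hydroxy-2-(propan-2-yl)butyl]-2-methyloxirane-2-carbaldehyde | O=C[C@@]1(C)O[C@@H]1[C@@H](O)[C@@H](C(C)C)CCBr | intermediate
10 | (1S,2R)-4-bromo-1-[(2R,3S)-3-formyl-3-methyloxiran-2-yl]-2-(propan-2-yl)butyl acetate | O=C[C@@]1(C)O[C@@H]1[C@@H](OC(C)=O)[C@@H](C(C)C)CCBr | intermediate
11 | 4,4,5,5-tetramethyl-2-(prop-2-en-1-yl)-1,3,2-dioxaborolane | C=CCB1OC(C)(C)C(C)(C)O1 | starting material
12 | (1S,2R)-4-bromo-1-{(2R,3R)-3-[(1R)-1-hydroxybut-3-en-1-yl]-3-methyloxiran-2-yl}-2-(propan-2-yl)butyl acetate | C=CC[C@@H](O)[C@@]1(C)O[C@@H]1[C@@H](OC(C)=O)[C@@H](C(C)C)CCBr | intermediate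
13 | (2Z)-2-methylbut-2-enoic acid, angelic acid | C/C=C(/C)C(=O)O | starting material
14 | (1S)-1-{(2R,3R)-3-[(1S,2R)-1-(acetyloxy)-4-bromo-2-(propan-2-yl)butyl]-2-methyloxiran-2-yl}but-3-en-1-yl (2Z)-2-methylbut-2-enoate | C=CC[C@H](OC(=O)/C(C)=C\C)[C@@]1(C)O[C@@H]1[C@@H](OC(C)=O)[C@@H](C(C)C)CCBr | intermediate
15 | 4,4,5,5-tetramethyl-2-(prop-1-en-2-yl)-1,3,2-dioxaborolane | C=C(C)B1OC(C)(C)C(C)(C)O1 | starting material
16 | (1S,3Z)-1-{(2R,3R)-3-[(1S,2R)-1-(acetyloxy)-4-bromo-2-(propan-2-yl)butyl]-2-methyloxiran-2-yl}-4-(4,4,5,5-tetramethyl-1,3,2-dioxaborolan-2-yl)pent-3-en-1-yl (2Z)-2-methylbut-2-enoate | C\C(B2OC(C)(C)C(C)(C)O2)=C/C[C@H](OC(=O)/C(C)=C\C)[C@@]1(C)O[C@@H]1[C@@H](OC(C)=O)[C@@H](C(C)C)CCBr | intermediate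
17 | (1S,3E)-1-{(2R,3R)-3-[(1S,2R)-1-(acetyloxy)-4-bromo-2-(propan-2-yl)butyl]-2-methyloxiran-2-yl}-4-iodopent-3-en-1-yl (2Z)-2-methylbut-2-enoate | C\C(I)=C/C[C@H](OC(=O)/C(C)=C\C)[C@@]1(C)O[C@@H]1[C@@H](OC(C)=O)[C@@H](C(C)C)CCBr | intermediate
18 | (1R,2S,4E,8R,9S,10R)-9-(acetyloxy)-1,5-dimethyl-8-(propan-2-yl)-11-oxabicyclo[8.1.0]undec-4-en-2-yl (2Z)-2-methylbut-2-enoate; in germacrane numbering (3S,4R,5R,6S,7R) | C/C=C(/C)C(=O)O[C@H]1C/C=C(\C)CC[C@H](C(C)C)[C@H](OC(C)=O)[C@H]2O[C@]12C | target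

## Step count and risks

Total step count: 10. Longest linear sequence: 10 steps (1 to 18); compounds 5, 11, 13 and 15 are bought.

The three steps most likely to fail:

Step 10, the proposed new ring closure. The ten-membered ring is strained, and reduction of either halide or dimerisation may win. Fallback with known chemistry, from 17 back to 18: NaI in acetone exchanges the bromide to give (1S,3E)-1-{(2R,3R)-3-[(1S,2R)-1-(acetyloxy)-4-iodo-2-(propan-2-yl)butyl]-2-methyloxiran-2-yl}-4-iodopent-3-en-1-yl (2Z)-2-methylbut-2-enoate F8. Zinc dust with LiCl in THF at rt inserts only into the alkyl C–I bond to give iodo{(3R,4S)-4-(acetyloxy)-4-[(2R,3R)-3-{(1S,3E)-4-iodo-1-[(2Z)-2-methylbut-2-enoyloxy]pent-3-en-1-yl}-3-methyloxiran-2-yl]-3-(propan-2-yl)butyl}zinc F9, which is not isolated. Slow addition of F9 to Pd(PPh3)4 in THF/DMA at 50 °C closes the ring by an intramolecular Negishi coupling, a thermal two-electron C(sp3)–C(sp2) coupling with a preformed organozinc and retention of alkene geometry, and gives 18.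

Step 2, the ozonolytic radical fragmentation. The primary radical can be lost by hydrogen transfer or alkene formation, and the γ-bromo alcohol can close to a tetrahydrofuran. Fallback without radicals, from 2 back to 7: ozonolysis in CH2Cl2/MeOH gives the same intermediate 3, and Ac2O/Et3N/DMAP then converts it by Criegee rearrangement into (3R,4S)-4-(acetyloxy)-5-oxo-3-(propan-2-yl)pentyl acetate F1. Wittig olefination with ethyl 2-(triphenylphosphoranylidene)propanoate gives ethyl (2E,4S,5R)-4,7-bis(acetyloxy)-2-methyl-5-(propan-2-yl)hept-2-enoate F2. K2CO3 in EtOH removes both acetates to give ethyl (2E,4S,5R)-4,7-dihydroxy-2-methyl-5-(propan-2-yl)hept-2-enoate F3. CBr4/PPh3 at 0 °C brominates only the primary alcohol to give ethyl (2E,4S,5R)-7-bromo-4-hydroxy-2-methyl-5-(propan-2-yl)hept-2-enoate F4, and i-Bu2AlH at −78 °C reduces the ester to 7.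

Step 7, the Mitsunobu angeloylation. The carbinol sits next to a fully substituted epoxide carbon, and angelic acid is a weak, isomerisable nucleophile. Fallback that separates inversion from angeloylation, from 12 back to 14: Mitsunobu reaction with the smaller, more acidic chloroacetic acid gives the inverted (1S)-1-{(2R,3R)-3-[(1S,2R)-1-(acetyloxy)-4-bromo-2-(propan-2-yl)butyl]-2-methyloxiran-2-yl}but-3-en-1-yl chloroacetate F5. NaHCO3 in aqueous MeOH at 0 °C cleaves the chloroacetate far faster than the acetate and frees (1S,2R)-4-bromo-1-{(2R,3R)-3-[(1S)-1-hydroxybut-3-en-1-yl]-3-methyloxiran-2-yl}-2-(propan-2-yl)butyl acetate F6. Separately, 13 with 2,4,6-trichlorobenzoyl chloride and Et3N gives (2Z)-2-methylbut-2-enoic 2,4,6-trichlorobenzoic anhydride F7, which acylates F6 in toluene at 80 °C with retention at C3 and without Z/E isomerisation to give 14.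

Further compounds

F1 | step 2 | (3R,4S)-4-(acetyloxy)-5-oxo-3-(propan-2-yl)pentyl acetate | O=C[C@@H](OC(C)=O)[C@@H](C(C)C)CCOC(C)=O
F2 | step 2 | ethyl (2E,4S,5R)-4,7-bis(acetyloxy)-2-methyl-5-(propan-2-yl)hept-2-enoate | CCOC(=O)/C(C)=C/[C@@H](OC(C)=O)[C@@H](C(C)C)CCOC(C)=O
F3 | step 2 | ethyl (2E,4S,5R)-4,7-dihydroxy-2-methyl-5-(propan-2-yl)hept-2-enoate | CCOC(=O)/C(C)=C/[C@@H](O)[C@@H](C(C)C)CCO
F4 | step 2 | ethyl (2E,4S,5R)-7-bromo-4-hydroxy-2-methyl-5-(propan-2-yl)hept-2-enoate | CCOC(=O)/C(C)=C/[C@@H](O)[C@@H](C(C)C)CCBr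
F5 | step 7 | (1S)-1-{(2R,3R)-3-[(1S,2R)-1-(acetyloxy)-4-bromo-2-(propan-2-yl)butyl]-2-methyloxiran-2-yl}but-3-en-1-yl chloroacetate | C=CC[C@H](OC(=O)CCl)[C@@]1(C)O[C@@H]1[C@@H](OC(C)=O)[C@@H](C(C)C)CCBr
F6 | step 7 | (1S,2R)-4-bromo-1-{(2R,3R)-3-[(1S)-1-hydroxybut-3-en-1-yl]-3-methyloxiran-2-yl}-2-(propan-2-yl)butyl acetate | C=CC[C@H](O)[C@@]1(C)O[C@@H]1[C@@H](OC(C)=O)[C@@H](C(C)C)CCBr
F7 | step 7 | (2Z)-2-methylbut-2-enoic 2,4,6-trichlorobenzoic anhydride | C/C=C(/C)C(=O)OC(=O)c1c(Cl)cc(Cl)cc1Cl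
F8 | step 10 | (1S,3E)-1-{(2R,3R)-3-[(1S,2R)-1-(acetyloxy)-4-iodo-2-(propan-2-yl)butyl]-2-methyloxiran-2-yl}-4-iodopent-3-en-1-yl (2Z)-2-methylbut-2-enoate | C\C(I)=C/C[C@H](OC(=O)/C(C)=C\C)[C@@]1(C)O[C@@H]1[C@@H](OC(C)=O)[C@@H](C(C)C)CCI
F9 | step 10 | iodo{(3R,4S)-4-(acetyloxy)-4-[(2R,3R)-3-{(1S,3E)-4-iodo-1-[(2Z)-2-methylbut-2-enoyloxy]pent-3-en-1-yl}-3-methyloxiran-2-yl]-3-(propan-2-yl)butyl}zinc | C\C(I)=C/C[C@H](OC(=O)/C(C)=C\C)[C@@]1(C)O[C@@H]1[C@@H](OC(C)=O)[C@@H](C(C)C)CC[Zn]I
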